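The winter run gives target quickly and then slows, so its readings are best read top row against bottom row.

| setting | midnight | winter | eta | epsilon | beta | zeta |
|---|---|---|---|---|---|---|
| starting material | 0.050 M | 0.050 M | 0.050 M | 0.050 M | 0.050 M | 0.050 M |
| partner | 0.075 M | 0.075 M | 0.0750 M | 0.0750 M | 0.0750 M | 0.0750 M |
| second substrate | 0.050 M | 0.075 M | 0.100 M | 0.100 M | 0.100 M | 0.100 M |
| protic impurity | 0.015 M | 0.015 M | 0.0150 M | 0.0150 M | 0.0150 M | 0.0150 M |
| temperature | 81 °C | 106 °C | 85 °C | 100 °C | 70 °C | 115 °C |
| remark | run made earlier | run made earlier |  |  |  |  |
| time |  |  | 3.0 d | 3.0 d | 3.0 d | 3.0 d |

- midnight (time / d: target / %): 0.250: 20.3; 0.833: 45.8; 1.25: 56.0; 2.00: 66.6; 3.00: 74.6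
- winter (time / h: target / %): 2.00: 27.6; 8.00: 57.6; 10.0: 61.0; 15.0: 66.6; 25.0: 71.5

(readings scatter by 0.3 percentage points)



- the best flask by amount of target, in percent of the starting material charged; "all alike" if 1.5 percentage points covers them all (eta / epsilon / beta / zeta / all alike)
- amount of target at the end, in percent of the starting material charged, eta
- amount of target at the end, in percent of the starting material charged, epsilon
- amount of target at the end, in percent of the starting material charged, beta
- amount of target at the end, in percent of the starting material charged, zeta

Over its first 2.00 h winter gains 27.6 %, but between 15.0 h and 25.0 h it gains 4.9 percentage points, so the pace has fallen by a factor of 28.2. The mean of those last two rows is 69.0 %, and by that point a rate first order in starting material and in partner, with target as the sole taker of partner, has fallen from its start by a factor of 5.99, so winter slows more than that step allows.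

The reckoning here takes the second substrate to be a rival for partner, which makes the balance of partner the thing to write: charged c(partner) equals remaining c(partner) plus c(target) plus whatever else has taken partner. The charges give 0.0250 M of partner beyond the starting material, and this partner surplus, the excess over the limiting reagent, is what a rival may take while full conversion stays possible. The shortfall of target below the starting material charged is then the partner taken elsewhere, plus the partner left, minus the surplus. The asked recipes hold 4.00 times the surplus as second substrate, and twice the midnight charge, so this reckoning expects them below the 74.6 % of midnight.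

The forecast differs: holding that “deactivation is much steeper” than the main rate, it names eta as best, with 98 % (96 % to 99.3 %), epsilon 96 %, beta 90.7 % and zeta 54 %.

The flasks give 68.4 % in eta, 63.8 % in epsilon, 55.3 % in beta and 53.5 % in zeta, so eta is best as forecast, and zeta falls within its range, while eta stands 30 points below the forecast.

    starting material + partner ⇌ target (K = 290 /M, k = 0.250 /M/h, Ea = 71.0 kJ/mol, ΔH = 31.0 kJ/mol)
    second substrate + partner → second product (k = 0.0710 /M/h, Ea = 94.0 kJ/mol)
    second substrate ⇌ dormant form (K = 0.210, k = 0.00980 /h, Ea = 116 kJ/mol, ΔH = −37.0 kJ/mol)
    second substrate + protic impurity → quenched substrate (k = 1.70 /M/h, Ea = 82.0 kJ/mol)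
    (constants at 70 °C)

At 3.00 d in eta the forward step to target uses partner at 0.84 of the rate of the step to second product, slower. Second product in eta stands at 0.0320 M, above the surplus, and with 0.00882 M of partner left the balance puts target 31.6 % short of the charge. In a neighbouring flask, eta repeated at 110 °C, second product reaches 0.0458 M against the same surplus, so the balance gives a shortfall of 43.0 %; the computed target there is 57.0 %.

Readings and results stem from a simulated flask with constants of no real substance; noise was put on by code.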